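If you want to know what a cold flask holds at its end, count its relaxations. That was the proposal at the meeting on these four flasks.

| setting | dusk | winter | south-west | north-west | south | east |
|---|---|---|---|---|---|---|
| L | 10 mM | 10 mM | 10 mM | 10 mM | 10 mM | 10 mM |
| Z | 44 µM | 98 µM | 65 µM | 65 µM | 65 µM | 65 µM |
| temperature | −20 °C | 13 °C | 5 °C | −15 °C | −35 °C | 25 °C |
| remark | run made earlier | run made earlier |  |  |  |  |
| time |  |  | 50 min | 50 min | 50 min | 50 min |

| run | time / min | Q / % | L / % |
|---|---|---|---|
| dusk | 8.00 | 43.8 | 53.9 |
| dusk | 15.0 | 56.4 | 38.6 |
| dusk | 20.0 | 61.0 | 32.5 |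
| dusk | 30.0 | 63.8 | 29.3 |
| dusk | 60.0 | 62.4 | 25.7 |
| dusk | 90.0 | 59.3 | 24.2 |
| winter | 2.00 | 7.9 | 24.8 |
| winter | 6.00 | 1.3 | 2.5 |
| winter | 10.0 | 0 | 0.2 |
| winter | 15.0 | 0 | 0.2 |
| winter | 25.0 | 0.8 | 0 |
| winter | 30.0 | 0.1 | 0.1 |

(each reading ± 0.5 percentage points)

- the flask with the highest amount of Q, in percent of the L charged ("all alike" if they lie within 1.5 percentage points) (south-west / north-west / south / east / all alike)
- final Q, as a percentage of the L charged, in south-west
- final Q, as a percentage of the L charged, in north-west
- final Q, as a percentage of the L charged, in south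
- final Q, as a percentage of the L charged, in east

The first speaker took f = Q/(L+Q) from the dusk run, since f ignores what has left for J. There f read 44.8% after 8.00 min and 71.0% after 90.0 min. Taking the later reading as the ceiling and the approach as exponential, she read a pseudo-first-order relaxation constant λ of 0.125 min⁻¹ for the dusk run.

The second speaker scaled λ in proportion to Z, from 44 µM to 65 µM. From the forecast he borrowed a drop of λ by a factor of 3 between −20 °C and −35 °C, and he called it a guess. Multiplying by 50 min, he got 3.07 for south, the relaxation count N, meaning λ times the time. On his reckoning, south keeps 4.64% of its distance from equilibrium.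

The third speaker recalled that L + Q read 32.7% after 2.00 min in the winter run, and she judged the warm flasks not worth counting.

The forecast was then minuted: south highest, at 80% (70% to 87%), north-west 49% (43% to 54%), south-west 0.05%, east 0%. Its ground for south was “Nearly equilibrated by 50 min, little loss”.

Highest stands south: the flasks give 78.7% in south, 49.0% in north-west, 0.00885% in south-west and 0% in east.

    L → J (k = 0.250 min⁻¹, Ea = 90.0 kJ mol⁻¹)
    L + Z ⇌ Z + Q (K = 0.460, k = 9900 M⁻¹ min⁻¹, Ea = 38.0 kJ mol⁻¹, ΔH = −38.0 kJ mol⁻¹)
    (constants at 5 °C)

In south the forward rate of the reversible step alone uses L 110 times as fast as the path to J at 50.0 min, and J stands at 0.834% there. With the equilibrium constant K = 7.27 of south, the forward half-life of 17 min gives south a count of 2.32, lower than the carried N, and south holds 20.4% of L at its end. Going round once more, the carried N corrected by 0.755 and scaled to 0.026 mM of Z gives the neighbour of south 0.927, hence Q of 53.1%. That neighbour computes to 52.7%.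

Readings and results were generated by integration from invented constants; the scatter is artificial.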